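**Plan**

- Numbering: ring C1 (aryloxy), C2=C3 (methyl on C3), C4 (OH), C5, C6; side chain C1′ (methyl), C2′, C3′ (ketone). The retrosynthesis cuts the trienone C=C next to the ether-bearing arene (boron-templated aldol), the C3′–alkenyl bond (acyl Stille), the O–aryl bond (SNAr), then C5–C6 and C2=C3 of the ring.
- Enabling feature: with C4 as a ketone the ring is a 2-methylcyclohex-2-enone in which C6 lies β to the C4 carbonyl through C5. C5 of a propionylacetate can therefore add to the β-carbon of an enal (C6), and the ethyl-ketone carbon (C3) can then condense on the aldehyde carbon (C2).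
- Forward order: chiral-pool enal; the cyclohexenone (the only ring made) in step 4; oxygenation at C1 with lactone closure; C4 reduction and silylation; lactone opening with SNAr arylation; isobutenyl ketone; desilylation; curcuminoid arm last.
- Stereochemistry: C1′ from the (S)-methylsuccinate half ester; C6 from the (S)-diarylprolinol silyl ether; C1 by peracid attack anti to the C6 chain; C4 by (R)-CBS reduction; the E-alkenes of the arm from the aldol condensations.

Key step: step 4

Remark: the 1,3-diketone of 23 and 24 is written as one enol tautomer; the tautomers interconvert freely, so no step addresses this.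

Step 1
Reactants: 1 (S)-4-methoxy-2-methyl-4-oxobutanoic acid
Product: 2 methyl (3S)-4-hydroxy-3-methylbutanoate
Conditions: BH3·SMe2, THF, −10 °C to rt; MeOH, then cold aqueous work-up
Reagents that add atoms: none
Why: Chemoselective borane reduction, in which the free acid reacts through its acyloxyborane far faster than the methyl ester, leaves the stereocentre untouched, and a cold non-acidic work-up keeps the hydroxy ester from closing to the butyrolactone.

Step 2
Reactants: 2 methyl (3S)-4-hydroxy-3-methylbutanoate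
Product: 3 methyl (3S)-3-methyl-4-oxobutanoate
Conditions: TEMPO (cat.), PhI(OAc)2, CH2Cl2, rt
Reagents that add atoms: none
Why: TEMPO/oxoammonium oxidation stops at the aldehyde under essentially neutral conditions, so the α-stereocentre should survive, and the crude aldehyde is used at once.

Step 3
Reactants: 3 methyl (3S)-3-methyl-4-oxobutanoate; 4 (triphenylphosphoranylidene)acetaldehyde
Product: 5 methyl (3S,4E)-3-methyl-6-oxohex-4-enoate
Conditions: 4 (1.05 equiv), toluene, 60 °C
Reagents that add atoms: none
Why: Wittig olefination with the stabilised formylmethylene ylide gives the E-enal, and the weakly basic ylide used near stoichiometry should neither epimerise 3 nor homologate 5 further.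

Step 4
Reactants: 5 methyl (3S,4E)-3-methyl-6-oxohex-4-enoate; 6 tert-butyl 3-oxopentanoate
Product: 8 methyl (3S)-3-[(1R)-4-methyl-3-oxocyclohex-4-en-1-yl]butanoate, via Michael adduct 7 (not isolated)
Conditions: (S)-2-{bis[3,5-bis(trifluoromethyl)phenyl][(trimethylsilyl)oxy]methyl}pyrrolidine (10 mol%), 6 (1.5 equiv), toluene (concentrated), 0 °C to rt; then TsOH·H2O (20 mol%), toluene, 80 °C
Reagents that add atoms: none
Why: The amine condenses with 5 to an E-iminium ion, the enol of 6 adds through its active methylene to the β-carbon and hydrolysis releases 7; TsOH then drives aldol condensation of the ethyl-ketone α-carbon onto the aldehyde, cleaves the tert-butyl ester and the β-keto acid decarboxylates. The closest known reaction type is the diarylprolinol silyl ether catalysed Michael addition of β-keto esters to enals followed by acid-promoted aldol condensation and decarboxylation to 5-substituted cyclohex-2-enones. The ring closes in a 6-(enolendo)-exo-trig aldol mode, the only other enol/carbonyl pairings being four-membered. C6 is set by the catalyst: the diaryl(silyloxy)methyl group of the (S)-amine covers one face of the s-trans E-iminium ion, so the nucleophile enters from the other, which corresponds to 6R beside the unchanged 1′S centre. The step needs conjugate addition to outrun γ-deprotonation of the iminium ion, since dienamine formation would epimerise C1′; the γ-hydrogen is a hindered tertiary C–H, and an excess of the reactive keto ester, the weakly basic bis(trifluoromethyl)aryl catalyst, the absence of added base and low temperature all favour addition. The methyl ester is inert to both stages, and the stereocentre at the keto ester carbon of 7 is lost on decarboxylation.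

Step 5
Reactants: 8 methyl (3S)-3-[(1R)-4-methyl-3-oxocyclohex-4-en-1-yl]butanoate
Product: 9 methyl (3S)-3-[(1R)-5-{[tert-butyl(dimethyl)silyl]oxy}-4-methylcyclohexa-2,4-dien-1-yl]butanoate
Conditions: TBSOTf (1.2 equiv), Et3N, CH2Cl2, 0 °C to rt
Reagents that add atoms: tert-butyldimethylsilyl trifluoromethanesulfonate, CC(C)(C)[Si](C)(C)OS(=O)(=O)C(F)(F)F
Why: Soft enolisation (O-silylation, then amine deprotonation) under equilibrating conditions should remove the γ-hydrogen at C1 and give the through-conjugated 1-silyloxy-1,3-diene, as with other α-alkyl cyclohexenones and steroidal 4-en-3-ones, while the much less basic ester carbonyl is not silylated.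

Step 6
Reactants: 9 methyl (3S)-3-[(1R)-5-{[tert-butyl(dimethyl)silyl]oxy}-4-methylcyclohexa-2,4-dien-1-yl]butanoate
Product: 11 (4S,4aR,8aR)-4,7-dimethyl-3,4,4a,5-tetrahydro-2H-chromene-2,6(8aH)-dione, via hydroxy enone ester 10 (not isolated)
Conditions: mCPBA, CH2Cl2, −20 to 0 °C; aqueous work-up; then PPTS (cat.), CH2Cl2, rt
Reagents that add atoms: 3-chloroperbenzoic acid, OOC(=O)c1cccc(Cl)c1
Why: Vinylogous Rubottom oxidation, in which the peracid epoxidises the distal C1=C2 bond anti to the adjacent C6 substituent and silyloxy-assisted opening returns the enone with C1–OH trans to the chain (1R), is followed by acid-catalysed closure of the δ-hydroxy ester to the trans-fused δ-lactone, which masks both C1–OH and the carboxyl group.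

Step 7
Reactants: 11 (4S,4aR,8aR)-4,7-dimethyl-3,4,4a,5-tetrahydro-2H-chromene-2,6(8aH)-dione
Product: 12 (4S,4aR,6S,8aR)-6-hydroxy-4,7-dimethyl-3,4,4a,5,6,8a-hexahydro-2H-chromen-2-one
Conditions: (R)-2-methyl-CBS-oxazaborolidine (0.3 equiv), BH3·SMe2, THF, −30 °C; MeOH, then aqueous work-up
Reagents that add atoms: none
Why: CBS reduction, in which the oxazaborolidine–borane complex binds the enone carbonyl anti to the larger α-methylalkenyl flank and delivers hydride 1,2, should with the (R)-catalyst give the ring C4 (S) alcohol cis to the lactone oxygen against the substrate's preference for axial hydride entry, the lactone being inert to borane at this temperature.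

Step 8
Reactants: 12 (4S,4aR,6S,8aR)-6-hydroxy-4,7-dimethyl-3,4,4a,5,6,8a-hexahydro-2H-chromen-2-one
Product: 13 (4S,4aR,6S,8aR)-4,7-dimethyl-6-{[tri(propan-2-yl)silyl]oxy}-3,4,4a,5,6,8a-hexahydro-2H-chromen-2-one
Conditions: TIPSOTf, 2,6-lutidine, CH2Cl2, 0 °C
Reagents that add atoms: triisopropylsilyl trifluoromethanesulfonate, CC(C)[Si](C(C)C)(C(C)C)OS(=O)(=O)C(F)(F)F
Why: Standard silylation of a secondary allylic alcohol with a silyl triflate and a hindered pyridine base, the triisopropylsilyl group being chosen because it should neither migrate to the C1 alkoxide nor cleave under the basic conditions of step 9.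

Step 9
Reactants: 13 (4S,4aR,6S,8aR)-4,7-dimethyl-6-{[tri(propan-2-yl)silyl]oxy}-3,4,4a,5,6,8a-hexahydro-2H-chromen-2-one; 14 4-fluoro-3-methoxybenzaldehyde
Product: 16 (3S)-3-[(1R,2R,5S)-2-(4-formyl-2-methoxyphenoxy)-4-methyl-5-{[tri(propan-2-yl)silyl]oxy}cyclohex-3-en-1-yl]butanoic acid, via potassium hydroxy carboxylate 15 (not isolated)
Conditions: KOH (1.05 equiv), THF/H2O, rt; evaporate, toluene azeotrope; NaH (1.2 equiv), DMF, 0 °C; 14, 0 °C to rt; cold dilute HCl to pH 4
Reagents that add atoms: potassium hydroxide, [K+].[OH-]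
Why: Saponification turns the lactone into a carboxylate that cannot re-lactonise under base, and the C1 alkoxide then displaces the fluoride para to the formyl group by addition–elimination (SNAr), which leaves the C1–O bond and so the C1 configuration untouched.

Step 10
Reactants: 16 (3S)-3-[(1R,2R,5S)-2-(4-formyl-2-methoxyphenoxy)-4-methyl-5-{[tri(propan-2-yl)silyl]oxy}cyclohex-3-en-1-yl]butanoic acid; 17 tributyl(2-methylprop-1-en-1-yl)stannane
Product: 19 4-{[(1R,4S,6R)-3-methyl-6-[(2S)-6-methyl-4-oxohept-5-en-2-yl]-4-{[tri(propan-2-yl)silyl]oxy}cyclohex-2-en-1-yl]oxy}-3-methoxybenzaldehyde, via acid chloride 18 (not isolated)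
Conditions: 1-chloro-N,N,2-trimethylprop-1-en-1-amine, CH2Cl2, 0 °C to rt; evaporate; 17, Pd2(dba)3 (2.5 mol%), P(2-furyl)3 (10 mol%), THF, rt
Reagents that add atoms: none
Why: Stille acylation, in which the acid chloride formed under neutral conditions adds oxidatively to zerovalent palladium, the 2-methylpropenyl group is transferred from tin and reductive elimination gives the enone, tolerates the aryl aldehyde that an organomagnesium route would attack.

Step 11
Reactants: 19 4-{[(1R,4S,6R)-3-methyl-6-[(2S)-6-methyl-4-oxohept-5-en-2-yl]-4-{[tri(propan-2-yl)silyl]oxy}cyclohex-2-en-1-yl]oxy}-3-methoxybenzaldehyde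
Product: 20 4-{[(1R,4S,6R)-4-hydroxy-3-methyl-6-[(2S)-6-methyl-4-oxohept-5-en-2-yl]cyclohex-2-en-1-yl]oxy}-3-methoxybenzaldehyde
Conditions: HF·pyridine, pyridine, THF, 0 °C to rt
Reagents that add atoms: none
Why: Fluoride-driven Si–O cleavage with pyridine-buffered HF removes the silyl ether without the basicity that could start aldol chemistry between aldehyde and ketone or the acidity that could ionise the allylic C–O bonds.

Step 12
Reactants: 21 4-hydroxybenzaldehyde; 22 pentane-2,4-dione
Product: 23 (3Z,5E)-4-hydroxy-6-(4-hydroxyphenyl)hexa-3,5-dien-2-one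
Conditions: 22 (3 equiv), B2O3, EtOAc, 70 °C; 21, B(OnBu)3; n-BuNH2 (0.2 equiv), 70 °C; then 0.4 M HCl, 50 °C
Reagents that add atoms: none
Why: Boron-templated aldol (Knoevenagel-type) condensation, in which chelation of the diketone blocks its central carbon and the amine catalyses condensation of a terminal methyl with the aldehyde to the E-alkene, is held to one arm by the excess of 22.

Step 13
Reactants: 20 4-{[(1R,4S,6R)-4-hydroxy-3-methyl-6-[(2S)-6-methyl-4-oxohept-5-en-2-yl]cyclohex-2-en-1-yl]oxy}-3-methoxybenzaldehyde; 23 (3Z,5E)-4-hydroxy-6-(4-hydroxyphenyl)hexa-3,5-dien-2-one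
Product: 24 demethoxybisabolocurcumin ether, (1E,4Z,6E)-5-hydroxy-1-(4-hydroxyphenyl)-7-(4-{[(1R,4S,6R)-4-hydroxy-3-methyl-6-[(2S)-6-methyl-4-oxohept-5-en-2-yl]cyclohex-2-en-1-yl]oxy}-3-methoxyphenyl)hepta-1,4,6-trien-3-one
Conditions: 23 (1.2 equiv), B2O3, EtOAc, 70 °C; 20, B(OnBu)3; n-BuNH2 (0.2 equiv), 70 °C; then 10% aqueous AcOH, rt
Reagents that add atoms: none
Why: In this second boron-templated aldol condensation only the methyl group of chelated 23 is activated, so it should condense with the aryl aldehyde of 20 to the E-alkene while the unchelated isobutenyl ketone stays inert, the hydroxyl groups travel as borates, and a mild acidic work-up spares the allylic ether and alcohol.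

**Compound list**

1 | (S)-4-methoxy-2-methyl-4-oxobutanoic acid | OC(=O)[C@@H](C)CC(=O)OC | starting material
2 | methyl (3S)-4-hydroxy-3-methylbutanoate | OC[C@@H](C)CC(=O)OC | intermediate
3 | methyl (3S)-3-methyl-4-oxobutanoate | O=C[C@@H](C)CC(=O)OC | intermediate
4 | (triphenylphosphoranylidene)acetaldehyde | O=CC=P(c1ccccc1)(c1ccccc1)c1ccccc1 | starting material
5 | methyl (3S,4E)-3-methyl-6-oxohex-4-enoate | COC(=O)C[C@H](C)/C=C/C=O | intermediate
6 | tert-butyl 3-oxopentanoate | CCC(=O)CC(=O)OC(C)(C)C | starting material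
7 | 1-tert-butyl 6-methyl (3S,4S)-4-methyl-3-(2-oxoethyl)-2-propanoylhexanedioate (both C2 epimers; not isolated) | CCC(=O)C(C(=O)OC(C)(C)C)[C@@H](CC=O)[C@@H](C)CC(=O)OC | intermediate
8 | methyl (3S)-3-[(1R)-4-methyl-3-oxocyclohex-4-en-1-yl]butanoate | O=C1C[C@H]([C@@H](C)CC(=O)OC)CC=C1C | intermediate
9 | methyl (3S)-3-[(1R)-5-{[tert-butyl(dimethyl)silyl]oxy}-4-methylcyclohexa-2,4-dien-1-yl]butanoate | CC1=C(O[Si](C)(C)C(C)(C)C)C[C@@H](C=C1)[C@@H](C)CC(=O)OC | intermediate
10 | methyl (3S)-3-[(1R,2R)-2-hydroxy-4-methyl-5-oxocyclohex-3-en-1-yl]butanoate (not isolated) | O[C@H]1C=C(C)C(=O)C[C@@H]1[C@@H](C)CC(=O)OC | intermediate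
11 | (4S,4aR,8aR)-4,7-dimethyl-3,4,4a,5-tetrahydro-2H-chromene-2,6(8aH)-dione | O=C1O[C@H]2C=C(C)C(=O)C[C@@H]2[C@@H](C)C1 | intermediate
12 | (4S,4aR,6S,8aR)-6-hydroxy-4,7-dimethyl-3,4,4a,5,6,8a-hexahydro-2H-chromen-2-one | O=C1O[C@H]2C=C(C)[C@@H](O)C[C@@H]2[C@@H](C)C1 | intermediate
13 | (4S,4aR,6S,8aR)-4,7-dimethyl-6-{[tri(propan-2-yl)silyl]oxy}-3,4,4a,5,6,8a-hexahydro-2H-chromen-2-one | O=C1O[C@H]2C=C(C)[C@@H](O[Si](C(C)C)(C(C)C)C(C)C)C[C@@H]2[C@@H](C)C1 | intermediate
14 | 4-fluoro-3-methoxybenzaldehyde | COc1cc(C=O)ccc1F | starting material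
15 | potassium (3S)-3-[(1R,2R,5S)-2-hydroxy-4-methyl-5-{[tri(propan-2-yl)silyl]oxy}cyclohex-3-en-1-yl]butanoate (not isolated) | O[C@H]1C=C(C)[C@@H](O[Si](C(C)C)(C(C)C)C(C)C)C[C@@H]1[C@@H](C)CC(=O)[O-].[K+] | intermediate
16 | (3S)-3-[(1R,2R,5S)-2-(4-formyl-2-methoxyphenoxy)-4-methyl-5-{[tri(propan-2-yl)silyl]oxy}cyclohex-3-en-1-yl]butanoic acid | COc1cc(C=O)ccc1O[C@H]1C=C(C)[C@@H](O[Si](C(C)C)(C(C)C)C(C)C)C[C@@H]1[C@@H](C)CC(=O)O | intermediate
17 | tributyl(2-methylprop-1-en-1-yl)stannane | CCCC[Sn](CCCC)(CCCC)C=C(C)C | starting material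
18 | (3S)-3-[(1R,2R,5S)-2-(4-formyl-2-methoxyphenoxy)-4-methyl-5-{[tri(propan-2-yl)silyl]oxy}cyclohex-3-en-1-yl]butanoyl chloride (not isolated) | COc1cc(C=O)ccc1O[C@H]1C=C(C)[C@@H](O[Si](C(C)C)(C(C)C)C(C)C)C[C@@H]1[C@@H](C)CC(=O)Cl | intermediate
19 | 4-{[(1R,4S,6R)-3-methyl-6-[(2S)-6-methyl-4-oxohept-5-en-2-yl]-4-{[tri(propan-2-yl)silyl]oxy}cyclohex-2-en-1-yl]oxy}-3-methoxybenzaldehyde | COc1cc(C=O)ccc1O[C@H]1C=C(C)[C@@H](O[Si](C(C)C)(C(C)C)C(C)C)C[C@@H]1[C@@H](C)CC(=O)C=C(C)C | intermediate
20 | 4-{[(1R,4S,6R)-4-hydroxy-3-methyl-6-[(2S)-6-methyl-4-oxohept-5-en-2-yl]cyclohex-2-en-1-yl]oxy}-3-methoxybenzaldehyde | COc1cc(C=O)ccc1O[C@H]1C=C(C)[C@@H](O)C[C@@H]1[C@@H](C)CC(=O)C=C(C)C | intermediate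
21 | 4-hydroxybenzaldehyde | O=Cc1ccc(O)cc1 | starting material
22 | pentane-2,4-dione | CC(=O)CC(C)=O | starting material
23 | (3Z,5E)-4-hydroxy-6-(4-hydroxyphenyl)hexa-3,5-dien-2-one | CC(=O)/C=C(\O)/C=C/c1ccc(O)cc1 | intermediate
24 | demethoxybisabolocurcumin ether | COc1cc(/C=C/C(O)=C/C(=O)/C=C/c2ccc(O)cc2)ccc1O[C@H]1C=C(C)[C@@H](O)C[C@@H]1[C@@H](C)CC(=O)C=C(C)C | target

**Step count**

Total: 13 steps. Longest linear sequence: 12 steps (steps 1 to 11, then step 13); step 12 is a one-step side branch.

**Steps most likely to fail**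

Step 4. The configuration at C1′ may be lost by reversible γ-deprotonation of the iminium ion, or face selection at C6 may be weak beside the neighbouring stereocentre. The fallback sets out from 3, comes back at 8 and uses no amine, so no dienamine can form. Aldehyde 3 would be condensed with 1-(triphenylphosphoranylidene)butan-2-one (CCC(=O)C=P(c1ccccc1)(c1ccccc1)c1ccccc1) in toluene to methyl (3S,4E)-3-methyl-6-oxooct-4-enoate F1. Rhodium-catalysed asymmetric conjugate addition of potassium vinyltrifluoroborate ([Rh(cod)2]BF4, BINAP, toluene/H2O) would then give methyl (3S,4S)-4-ethenyl-3-methyl-6-oxooctanoate F2; the BINAP antipode that places the vinyl group on the required face would be fixed on a model enone. Aldehyde-selective Wacker oxidation of the vinyl group (PdCl2(PhCN)2, CuCl2, AgNO2, O2, t-BuOH/MeNO2) would give methyl (3S,4R)-3-methyl-6-oxo-4-(2-oxoethyl)octanoate F3, and TsOH in toluene at 80 °C would close F3 by the same aldol condensation to 8.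

Step 7. Facial selectivity may be poor, because the catalyst has to overrule the substrate's preference for axial hydride entry, which leads to the C4 epimer. The fallback sets out from 11 and comes back at 12 by using that preference and then inverting. Luche reduction (NaBH4, CeCl3·7H2O, MeOH, −40 °C) would give (4S,4aR,6R,8aR)-6-hydroxy-4,7-dimethyl-3,4,4a,5,6,8a-hexahydro-2H-chromen-2-one F4. Mitsunobu inversion with 4-nitrobenzoic acid (PPh3, DIAD, THF) would give (4S,4aR,6S,8aR)-4,7-dimethyl-2-oxo-3,4,4a,5,6,8a-hexahydro-2H-chromen-6-yl 4-nitrobenzoate F5. Methanolysis (K2CO3, MeOH, 0 °C), followed by PPTS to re-close any opened lactone, would give 12.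

Step 9. The hindered secondary alkoxide may attack the ortho-methoxy fluoroarene slowly, while the aldehyde is consumed by alkoxide addition or disproportionation. The fallback sets out from 13 and comes back at 16, and reverses the polarity of the C1–O bond formation by Tsuji–Trost allylic etherification. Lactone 13 would be treated with 4-hydroxy-3-methoxybenzaldehyde (COc1cc(C=O)ccc1O), Pd2(dba)3 and PPh3 in THF at rt to 50 °C. Zerovalent palladium should ionise the allylic lactone C1–O bond with inversion, and the phenoxide should attack the less substituted allyl terminus C1 with a second inversion, giving 16 with net retention. This fallback makes no compound outside the list (entry F0).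

**Further compounds**

F1 | step 4 | methyl (3S,4E)-3-methyl-6-oxooct-4-enoate | CCC(=O)/C=C/[C@@H](C)CC(=O)OC
F2 | step 4 | methyl (3S,4S)-4-ethenyl-3-methyl-6-oxooctanoate | CCC(=O)C[C@@H](C=C)[C@@H](C)CC(=O)OC
F3 | step 4 | methyl (3S,4R)-3-methyl-6-oxo-4-(2-oxoethyl)octanoate | CCC(=O)C[C@@H](CC=O)[C@@H](C)CC(=O)OC
F4 | step 7 | (4S,4aR,6R,8aR)-6-hydroxy-4,7-dimethyl-3,4,4a,5,6,8a-hexahydro-2H-chromen-2-one | O=C1O[C@H]2C=C(C)[C@H](O)C[C@@H]2[C@@H](C)C1
F5 | step 7 | (4S,4aR,6S,8aR)-4,7-dimethyl-2-oxo-3,4,4a,5,6,8a-hexahydro-2H-chromen-6-yl 4-nitrobenzoate | O=C1O[C@H]2C=C(C)[C@@H](OC(=O)c3ccc(cc3)[N+](=O)[O-])C[C@@H]2[C@@H](C)C1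
F0 | step 9 | none | none
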